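**Strategy.** The quinone ring is cut into a two-carbon and a four-carbon piece. Its only CH and the neighbouring carbonyl carbon (the C=O between CH and the side-chain carbon) come from a silyloxyacetylene. The other four ring carbons come from a 2-alkyl-3-methoxycyclobutenone that already carries the aryl ketone chain. One thermal benzannulation (ring opening to a vinylketene, ketene–alkyne [2+2], ring opening, 6π closure) joins CH to the adjacent future methoxy carbon and the C–OSi carbon to the chain-bearing carbon. It exploits the alternating 1,3,5-oxygenation of the quinone ring and delivers a phloroglucinol with three differentiated oxygens; methylation, desilylation and para-oxidation finish the route.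

Key step: step 4

Remark: compounds 1, 2 and 6 are taken as purchasable; compound 4 is drawn as the diketo tautomer but should exist and react mainly as its enol (3-hydroxycyclobut-2-en-1-one form).

**Step 1**
Reactants: 1 cyclobutane-1,3-dione; 2 3-chloro-1-(3,4-dimethoxyphenyl)propan-1-one
Product: 4 2-[3-(3,4-dimethoxyphenyl)-3-oxopropyl]cyclobutane-1,3-dione, via aryl vinyl ketone 3 (not isolated)
Conditions: 1 (1.5 equiv), Et3N (2.5 equiv), MeCN, 0 °C to rt; 1 M HCl work-up
Reagents that add atoms: none
Why: Et3N eliminates HCl from 2 (E1cB) to the aryl vinyl ketone 3, and the triethylammonium enolate of the vinylogous acid 1 adds through its C2 (Michael addition of a cyclic 1,3-dione); the excess of 1 and the more hindered product enolate should hold the reaction at mono-alkylation.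

**Step 2**
Reactants: 4 2-[3-(3,4-dimethoxyphenyl)-3-oxopropyl]cyclobutane-1,3-dione
Product: 5 2-[3-(3,4-dimethoxyphenyl)-3-oxopropyl]-3-methoxycyclobut-2-en-1-one
Conditions: Me3SiCHN2 (1.1 equiv, 2 M in hexanes), toluene/MeOH 4:1, 0 °C; AcOH quench
Reagents that add atoms: (trimethylsilyl)diazomethane, C[Si](C)(C)C=[N+]=[N-]
Why: The enol of 4, a vinylogous carboxylic acid, protonates the diazoalkane and the resulting methylating species alkylates the enolate on oxygen (diazoalkane O-methylation); the two carbonyl groups of 4 are equivalent, so a single enol ether should form, and the aryl ketone is not acidic enough to react.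

**Step 3**
Reactants: 6 acetylene
Product: 9 (ethynyloxy)triisopropylsilane, via lithium acetylide 7 (not isolated), via lithium ethynolate 8 (not isolated)
Conditions: n-BuLi, THF, −78 °C; t-BuOOLi (from t-BuOOH and LiN(SiMe3)2), −78 to −20 °C; i-Pr3SiOTf, −78 °C to rt
Reagents that add atoms: lithium tert-butyl peroxide (made in the flask from tert-butyl hydroperoxide), CC(C)(C)OO[Li]; triisopropylsilyl trifluoromethanesulfonate, CC(C)[Si](C(C)C)(C(C)C)OS(=O)(=O)C(F)(F)F
Why: Electrophilic oxygen transfer from the lithium peroxide to the lithium acetylide gives the ynolate, and the bulky, hard silyl triflate should silylate it on oxygen (acetylide oxidation and ynolate O-silylation route to silyloxyalkynes); the triisopropylsilyl group is chosen because it slows the 1,3-shift to the silylketene.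

**Step 4**
Reactants: 5 2-[3-(3,4-dimethoxyphenyl)-3-oxopropyl]-3-methoxycyclobut-2-en-1-one; 9 (ethynyloxy)triisopropylsilane
Product: 14 4-[3-(3,4-dimethoxyphenyl)-3-oxopropyl]-3-methoxy-5-(triisopropylsilyloxy)phenol, via vinylketene 10 (not isolated), via 4-vinylcyclobutenone 11 (not isolated), via dienylketene 12 (not isolated), via cyclohexa-2,4-dienone 13 (not isolated)
Conditions: 9 (2 equiv), degassed toluene, 80 °C then 110 °C, sealed tube
Reagents that add atoms: none
Why: Heating opens cyclobutenone 5 by 4π-electrocyclic cleavage of its C(=O)–CH2 bond to vinylketene 10; the nucleophilic CH terminus of 9 adds to the ketene carbonyl carbon and the silyloxy-bearing carbon bonds to the ketene α-carbon that carries the side chain, giving 11, which opens again to dienylketene 12, closes to 13 and tautomerises to phenol 14. This is a Danheiser benzannulation, the closest known cases being cyclobutenones with a 3-oxygen substituent reacting with silyloxyalkynes. The transient four-membered ring of 11 closes by ketene–alkyne [2+2] cycloaddition, and the six-membered ring closes by thermal disrotatory 6π-electrocyclisation of 12, in which the ketene carbon bonds to the former ring CH2 carbon. No stereocenter survives: the quaternary carbon of 11 forms as a racemate and is destroyed on ring opening. The step needs regioselectivity in the [2+2] event, which the polarisation of the ynol ether (β-carbon nucleophilic) and of the ketene (central carbon electrophilic) secures, so that in 14 the new OH is meta to OSi and para to the side chain. It also needs the ketene to choose the alkyne over the side-chain aryl ketone, which the far higher ketenophilicity of the silyloxyalkyne, used in excess, should secure.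

**Step 5**
Reactants: 14 4-[3-(3,4-dimethoxyphenyl)-3-oxopropyl]-3-methoxy-5-(triisopropylsilyloxy)phenol
Product: 15 1-(3,4-dimethoxyphenyl)-3-[2,4-dimethoxy-6-(triisopropylsilyloxy)phenyl]propan-1-one
Conditions: MeI, K2CO3, acetone, 40 °C
Reagents that add atoms: iodomethane, CI
Why: Williamson O-methylation of the only free phenol; K2CO3 does not enolise the aryl ketone, and the hindered aryl silyl ether should survive anhydrous carbonate.

**Step 6**
Reactants: 15 1-(3,4-dimethoxyphenyl)-3-[2,4-dimethoxy-6-(triisopropylsilyloxy)phenyl]propan-1-one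
Product: 16 1-(3,4-dimethoxyphenyl)-3-(2-hydroxy-4,6-dimethoxyphenyl)propan-1-one
Conditions: Bu4NF (1.1 equiv), AcOH (1.1 equiv), THF, 0 °C
Reagents that add atoms: none
Why: Fluoride-induced cleavage of the aryl silyl ether; the acetic acid buffer keeps the phenol protonated, so that it does not add to the γ-ketone (chromanol formation) before oxidation.

**Step 7**
Reactants: 16 1-(3,4-dimethoxyphenyl)-3-(2-hydroxy-4,6-dimethoxyphenyl)propan-1-one
Product: 17 evelynin
Conditions: (KSO3)2NO (2.5 equiv), KH2PO4 buffer (pH 6), acetone/H2O, rt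
Reagents that add atoms: potassium nitrosodisulfonate, [K+].[K+].[O]N(S(=O)(=O)[O-])S(=O)(=O)[O-]
Why: Teuber oxidation: one nitrosodisulfonate radical removes the phenolic hydrogen, a second couples at the free para carbon (the CH between the two methoxy groups) and loss of imidodisulfonate gives the para-quinone; one ortho position is blocked by the side chain, para attack is preferred over the remaining ortho CH, and the dimethoxybenzoyl ring is not a phenol and should stay untouched.

**Compound list**
1 | cyclobutane-1,3-dione | O=C1CC(=O)C1 | starting material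
2 | 3-chloro-1-(3,4-dimethoxyphenyl)propan-1-one | COc1ccc(cc1OC)C(=O)CCCl | starting material
3 | 1-(3,4-dimethoxyphenyl)prop-2-en-1-one | COc1ccc(cc1OC)C(=O)C=C | intermediate
4 | 2-[3-(3,4-dimethoxyphenyl)-3-oxopropyl]cyclobutane-1,3-dione | COc1ccc(cc1OC)C(=O)CCC1C(=O)CC1=O | intermediate
5 | 2-[3-(3,4-dimethoxyphenyl)-3-oxopropyl]-3-methoxycyclobut-2-en-1-one | COC1=C(CCC(=O)c2ccc(OC)c(OC)c2)C(=O)C1 | intermediate
6 | acetylene | C#C | starting material
7 | lithium acetylide (HC≡CLi) | [Li]C#C | intermediate
8 | lithium ethynolate (HC≡COLi) | [Li]OC#C | intermediate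
9 | (ethynyloxy)triisopropylsilane | C#CO[Si](C(C)C)(C(C)C)C(C)C | intermediate
10 | 2-[3-(3,4-dimethoxyphenyl)-3-oxopropyl]-3-methoxybuta-1,3-dien-1-one | COC(=C)C(=C=O)CCC(=O)c1ccc(OC)c(OC)c1 | intermediate
11 | 4-[3-(3,4-dimethoxyphenyl)-3-oxopropyl]-4-(1-methoxyethenyl)-3-(triisopropylsilyloxy)cyclobut-2-en-1-one (racemic) | COC(=C)C1(CCC(=O)c2ccc(OC)c(OC)c2)C(=O)C=C1O[Si](C(C)C)(C(C)C)C(C)C | intermediate
12 | (3E)-4-[3-(3,4-dimethoxyphenyl)-3-oxopropyl]-5-methoxy-3-(triisopropylsilyloxy)hexa-1,3,5-trien-1-one | O=C=C/C(O[Si](C(C)C)(C(C)C)C(C)C)=C(/CCC(=O)c1ccc(OC)c(OC)c1)C(OC)=C | intermediate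
13 | 4-[3-(3,4-dimethoxyphenyl)-3-oxopropyl]-5-methoxy-3-(triisopropylsilyloxy)cyclohexa-2,4-dien-1-one | COC1=C(CCC(=O)c2ccc(OC)c(OC)c2)C(O[Si](C(C)C)(C(C)C)C(C)C)=CC(=O)C1 | intermediate
14 | 4-[3-(3,4-dimethoxyphenyl)-3-oxopropyl]-3-methoxy-5-(triisopropylsilyloxy)phenol | COc1cc(O)cc(O[Si](C(C)C)(C(C)C)C(C)C)c1CCC(=O)c1ccc(OC)c(OC)c1 | intermediate
15 | 1-(3,4-dimethoxyphenyl)-3-[2,4-dimethoxy-6-(triisopropylsilyloxy)phenyl]propan-1-one | COc1cc(OC)c(CCC(=O)c2ccc(OC)c(OC)c2)c(O[Si](C(C)C)(C(C)C)C(C)C)c1 | intermediate
16 | 1-(3,4-dimethoxyphenyl)-3-(2-hydroxy-4,6-dimethoxyphenyl)propan-1-one | COc1cc(O)c(CCC(=O)c2ccc(OC)c(OC)c2)c(OC)c1 | intermediate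
17 | evelynin, 2,6-dimethoxy-3-[3-(3,4-dimethoxyphenyl)-3-oxopropyl]cyclohexa-2,5-diene-1,4-dione | COC1=CC(=O)C(CCC(=O)c2ccc(OC)c(OC)c2)=C(OC)C1=O | target

**Total step count:** 7. **Longest linear sequence:** 6 (steps 1, 2, 4, 5, 6, 7).

**Steps most likely to fail**

Step 3. Monolithium acetylide may disproportionate to the insoluble dilithium species before oxygen transfer, the small ynolate may be silylated on carbon to give the silylketene, and the product may undergo a 1,3-silyl shift on storage. The fallback sets out from cyclobutenone 5 and comes back at phenol 14. Ethynyltrimethylsilane is lithiated with LiN(SiMe3)2, oxidised with t-BuOOLi and silylated on oxygen with i-Pr3SiOTf to give trimethyl{[(triisopropylsilyl)oxy]ethynyl}silane F1; here the lithium acetylide is stable at 0 °C and the carbon terminus is blocked. Heating 5 with F1 in toluene should run the same cascade to 4-[3-(3,4-dimethoxyphenyl)-3-oxopropyl]-5-methoxy-3-(triisopropylsilyloxy)-2-(trimethylsilyl)phenol F2. Ipso-protodesilylation of this electron-rich arylsilane with CF3CO2H in CH2Cl2 at 0 °C should then give 14.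

Step 4. Ring opening of the donor-substituted cyclobutenone may be slower than thermal loss of the silyloxyalkyne (silyl shift, oligomerisation), the vinylketene may dimerise or be trapped by the enolisable side-chain ketone, and the new phenol may be acylated by excess alkyne. The fallback sets out from chloro ketone 2 and comes back at 14; it makes vinylketene 10 without any electrocyclic opening, by 1,4-dehydrochlorination of an acyclic enoyl chloride near room temperature. Michael addition of methyl acetoacetate to 3 (formed from 2 with K2CO3 in acetone) gives methyl 2-acetyl-5-(3,4-dimethoxyphenyl)-5-oxopentanoate F3. O-Methylation of its enolate (K2CO3, Me2SO4, DMSO) gives methyl 2-[3-(3,4-dimethoxyphenyl)-3-oxopropyl]-3-methoxybut-2-enoate F4 as an E/Z mixture. LiOH hydrolysis gives 2-[3-(3,4-dimethoxyphenyl)-3-oxopropyl]-3-methoxybut-2-enoic acid F5, and (COCl)2 with catalytic DMF gives 2-[3-(3,4-dimethoxyphenyl)-3-oxopropyl]-3-methoxybut-2-enoyl chloride F6. Slow addition of Et3N to F6 and 9 in toluene at 0 °C to rt, then warming to 80 °C, should remove HCl across the acyl and γ-methyl positions to give 10 and carry the rest of the cascade through to 14.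

Step 1. A second Michael addition may occur onto the still-acidic product, the strained 1,3-dione may open by retro-Claisen cleavage under amine base, and the water-soluble acidic product may be lost on isolation. The fallback sets out from dione 1 and comes back at cyclobutenone 5; it methylates first and attaches the side chain by palladium-catalysed coupling in place of enolate alkylation. Me3SiCHN2 in toluene/MeOH converts 1 into 3-methoxycyclobut-2-en-1-one F7, and I2/pyridine in CH2Cl2 iodinates its α-carbon to 2-iodo-3-methoxycyclobut-2-en-1-one F8. Racemic 1-(3,4-dimethoxyphenyl)prop-2-en-1-ol F9 is made from 3,4-dimethoxybenzaldehyde and vinylmagnesium bromide (CH2=CHMgBr). A Heck reaction of F8 with F9 (Pd(OAc)2, Bu4NCl, NaHCO3, DMF, 40 °C) should end in β-hydride elimination toward the carbinol carbon; tautomerisation of the enol then delivers the saturated aryl ketone 5 directly.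

**Further compounds**
F1 | step 3 | trimethyl{[(triisopropylsilyl)oxy]ethynyl}silane | C[Si](C)(C)C#CO[Si](C(C)C)(C(C)C)C(C)C
F2 | step 3 | 4-[3-(3,4-dimethoxyphenyl)-3-oxopropyl]-5-methoxy-3-(triisopropylsilyloxy)-2-(trimethylsilyl)phenol | COc1cc(O)c([Si](C)(C)C)c(O[Si](C(C)C)(C(C)C)C(C)C)c1CCC(=O)c1ccc(OC)c(OC)c1
F3 | step 4 | methyl 2-acetyl-5-(3,4-dimethoxyphenyl)-5-oxopentanoate (racemic) | COC(=O)C(CCC(=O)c1ccc(OC)c(OC)c1)C(C)=O
F4 | step 4 | methyl 2-[3-(3,4-dimethoxyphenyl)-3-oxopropyl]-3-methoxybut-2-enoate (E/Z mixture, double bond left undefined) | COC(=O)C(CCC(=O)c1ccc(OC)c(OC)c1)=C(C)OC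
F5 | step 4 | 2-[3-(3,4-dimethoxyphenyl)-3-oxopropyl]-3-methoxybut-2-enoic acid (E/Z mixture) | OC(=O)C(CCC(=O)c1ccc(OC)c(OC)c1)=C(C)OC
F6 | step 4 | 2-[3-(3,4-dimethoxyphenyl)-3-oxopropyl]-3-methoxybut-2-enoyl chloride (E/Z mixture) | ClC(=O)C(CCC(=O)c1ccc(OC)c(OC)c1)=C(C)OC
F7 | step 1 | 3-methoxycyclobut-2-en-1-one | COC1=CC(=O)C1
F8 | step 1 | 2-iodo-3-methoxycyclobut-2-en-1-one | COC1=C(I)C(=O)C1
F9 | step 1 | 1-(3,4-dimethoxyphenyl)prop-2-en-1-ol (racemic) | COc1ccc(cc1OC)C(O)C=C
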